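**Retrosynthetic overview**

1. Feature: C2 of the flavanone unit is both the ether carbon on O1 and the benzylic carbon of the 4-hydroxyphenyl ring. With ring C opened it becomes the OCH2 carbon of a ring A 4-benzyloxybenzyl ether, whose electron-rich C–H lies 1,6 to C3.
2. Key disconnection (ring C, the last ring formed): the C2–C3 bond, by enantioselective dirhodium carbene C–H insertion of an α-(luteolin-8-yl) α-diazo ketone. C2 is set by the catalyst and C3 by equilibration to trans.
3. The diazo group comes from diazo transfer to a deoxybenzoin. The C3–C8'' bond comes from Pd-catalysed α-arylation of a ring A acetophenone with an 8-iodoluteolin derivative.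
4. Ring A comes from 2,4,6-trihydroxyacetophenone by three successive O-alkylations (benzyl at O4, then 4-benzyloxybenzyl at each ortho oxygen). The three luteolin rings are preformed in luteolin (catechol ketal, O7 silyl ether, O5 benzyl ether, C8 iodide).
5. End game: fluoride frees O7'' alone, sulfation follows, and one hydrogenolysis removes every benzylic group and the ketal.

Key step: step 10

Remark: BBn = 4-benzyloxybenzyl. In the biflavonoid the flavanone unit carries unprimed and single-primed locants and the luteolin unit double- and triple-primed locants.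
Remark: the target is drawn as the free hydrogen sulfate. The sulfate is carried as its sodium salt and protonated only in the last operation, because aryl hydrogen sulfates hydrolyse under acid.
Remark: Rh2(S-PTTL)4, dirhodium tetrakis[N-phthaloyl-(S)-tert-leucinate], is assumed to select the benzylic hydrogen that leads to 2R. If a trial run shows 2S, the mirror-image catalyst Rh2(R-PTTL)4 is used with nothing else changed.

**Route**

Step 1
Reactants: 1 luteolin
Product: 2 3',4'-O-(diphenylmethylene)luteolin
Conditions: Ph2CCl2, Ph2O, 175 °C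
Reagents that add atoms: dichlorodiphenylmethane, ClC(Cl)(c1ccccc1)c1ccccc1
Why: Ketalisation with a gem-dichloride should engage only the catechol, the one pair of hydroxyls that can close a five-membered 1,3-benzodioxole, leaving the 5- and 7-OH free.

Step 2
Reactants: 2 3',4'-O-(diphenylmethylene)luteolin
Product: 3 7-O-triisopropylsilyl ether of 2 (5-OH free)
Conditions: TIPSCl, imidazole, DMF, 0 °C → rt
Reagents that add atoms: triisopropylsilyl chloride, CC(C)[Si](Cl)(C(C)C)C(C)C
Why: Selective O-silylation should occur at the acidic, unhindered 7-OH because the 5-OH is held in a hydrogen bond to the C4 carbonyl.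

Step 3
Reactants: 3 7-O-triisopropylsilyl ether of 2
Product: 4 5-O-benzyl-3',4'-O-(diphenylmethylene)-7-O-(triisopropylsilyl)luteolin
Conditions: BnBr, Ag2O, 4 Å MS, DMF, rt, dark
Reagents that add atoms: benzyl bromide, BrCc1ccccc1
Why: Purdie-type O-alkylation, in which silver activates the benzylic bromide under neutral conditions, should etherify the chelated 5-OH while sparing the aryl silyl ether at O7, which hydride or carbonate bases in DMF would cleave.

Step 4
Reactants: 4 5-O-benzyl-3',4'-O-(diphenylmethylene)-7-O-(triisopropylsilyl)luteolin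
Product: 5 8-iodo derivative of 4
Conditions: NIS, TFA (cat.), CH2Cl2/MeCN, 0 °C → rt
Reagents that add atoms: N-iodosuccinimide, O=C1CCC(=O)N1I
Why: Electrophilic aromatic iodination of a 5,7-dietherified flavone should go to C8 (ortho to O7 and O1, para to O5), since C6 sits between the two bulky ethers and ring B is deactivated by the pyranone.

Step 5
Reactants: 6 2,4,6-trihydroxyacetophenone
Product: 7 1-(4-benzyloxy-2,6-dihydroxyphenyl)ethanone
Conditions: BnBr (1.0 equiv), K2CO3 (1.0 equiv), DMF, 0 °C → rt
Reagents that add atoms: benzyl bromide, BrCc1ccccc1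
Why: Williamson etherification with one equivalent of base should go to the 4-OH, the most acidic hydroxyl (para to the acetyl group) and the only one that is neither chelated to the carbonyl nor flanked by the acetyl group.

Step 6
Reactants: 7 1-(4-benzyloxy-2,6-dihydroxyphenyl)ethanone; 8 4-benzyloxybenzyl chloride
Product: 9 1-[4-benzyloxy-2-(4-benzyloxybenzyloxy)-6-hydroxyphenyl]ethanone
Conditions: K2CO3, TBAI (cat.), acetone, reflux
Reagents that add atoms: none
Why: Williamson etherification under mild carbonate conditions, with the benzylic chloride activated as the iodide by Finkelstein exchange, should alkylate one of the two equivalent ortho hydroxyls and then stop because the remaining hydroxyl is locked in a hydrogen bond to the ketone.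

Step 7
Reactants: 9 1-[4-benzyloxy-2-(4-benzyloxybenzyloxy)-6-hydroxyphenyl]ethanone; 8 4-benzyloxybenzyl chloride
Product: 10 1-[4-benzyloxy-2,6-bis(4-benzyloxybenzyloxy)phenyl]ethanone
Conditions: Cs2CO3, TBAI (cat.), DMF, 60 °C
Reagents that add atoms: none
Why: Williamson etherification of the chelated phenol should succeed through the dissociated caesium phenoxide in warm DMF, and O-alkylation should outrun C-alkylation because the methyl ketone is far less acidic than the phenol.

Step 8
Reactants: 10 1-[4-benzyloxy-2,6-bis(4-benzyloxybenzyloxy)phenyl]ethanone; 5 8-iodo derivative of 4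
Product: 11 deoxybenzoin 1-[4-benzyloxy-2,6-bis(4-benzyloxybenzyloxy)phenyl]-2-(luteolin-8-yl)ethanone (luteolin unit protected as in 4)
Conditions: Pd2(dba)3 (cat.), XPhos, K3PO4, toluene, 90 °C
Reagents that add atoms: none
Why: Buchwald–Hartwig-type α-arylation of the methyl ketone enolate should succeed because the bulky biaryl phosphine allows oxidative addition at the di-ortho-substituted iodide and fast C–C reductive elimination, K3PO4 spares the flavone and the silyl ether, and the congestion of the product blocks a second arylation.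

Step 9
Reactants: 11 deoxybenzoin
Product: 12 diazo ketone (2-diazo derivative of 11)
Conditions: p-ABSA, DBU, anhydrous MeCN/CH2Cl2, 0 °C → rt, dark
Reagents that add atoms: 4-acetamidobenzenesulfonyl azide, CC(=O)Nc1ccc(cc1)S(=O)(=O)N=[N+]=[N-]
Why: Regitz diazo transfer should work because the methylene is acidified by both the ketone and the aryl ring, so DBU gives the enolate, which attacks the terminal azide nitrogen and expels the sulfonamide.

Step 10
Reactants: 12 diazo ketone
Product: 14 (2R,3S)-2,3-trans protected biflavonoid (7,4'-di-O-benzyl-5-O-BBn-naringenin bonded from C3 to C8'' of the luteolin unit protected as in 4), via cis C3 epimer 13 (not isolated)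
Conditions: Rh2(S-PTTL)4 (2 mol%), PhCF3, 0 °C → rt; then PPTS (cat.), CH2Cl2, rt
Reagents that add atoms: none
Why: Rh2(S-PTTL)4 adds to the diazo carbon of 12, N2 leaves, and the electrophilic rhodium-bound aryl keto carbene at the future C3 engages the hydridic C–H bond of one ring A OCH2Ar group in an asynchronous three-centre transition state in which the positive charge building at the future C2 is carried by O1 and by the 4-benzyloxyphenyl ring. The closest known reaction type is the dirhodium carboxylate-catalysed intramolecular C–H insertion of 2-alkoxyphenyl α-diazo ketones next to the ether oxygen, which gives 2,3-disubstituted chroman-4-ones, also with chiral carboxylates. Ring C closes by 1,6-C–H insertion (new C2–C3 bond; ring atoms C3, C4, C4a, C8a, O1, C2), the usual 1,5 mode being unavailable because the fifth atom of the chain is the ether oxygen. C2 is set by the chiral carboxylate pocket, which picks one of the two enantiotopic benzylic hydrogens and replaces it with retention, while C3 is set thermodynamically, since the cis epimer 13 should enolise under PPTS to the diequatorial 2,3-trans isomer 14 without touching C2. The step needs insertion to beat formation of the five-membered oxonium ylide at O1 and 1,2-shift of its benzyl group, which is favoured because that oxygen is a poor donor (conjugated to the ortho acyl group), the C–H bond is doubly activated, and the bulky phthalimido carboxylate in a non-coordinating solvent disfavours the ylide path. Site selectivity follows from symmetry (the two ortho BBn ethers are equivalent, so either leads to 14, and the one left over is a hydrogenolysable protecting group) and from the lack of any other activated C–H within reach, since the O7'' silyl ether, the ketal and the remote benzyl ethers offer none.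

Step 11
Reactants: 14 (2R,3S)-2,3-trans protected biflavonoid
Product: 15 7''-phenol (14 without the silyl group)
Conditions: TBAF, AcOH, THF, 0 °C
Reagents that add atoms: none
Why: Fluoride cleavage of the aryl silyl ether is driven by the Si–F bond, and the acetic acid buffer should keep the medium non-basic so that C3 enolate formation and retro-oxa-Michael opening of ring C, which would erode C2, are avoided.

Step 12
Reactants: 15 7''-phenol
Product: 16 sodium 7''-O-sulfate of 15
Conditions: SO3·pyridine, pyridine, 45 °C; then aq. NaHCO3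
Reagents that add atoms: sulfur trioxide–pyridine complex, [O-]S(=O)(=O)[n+]1ccccc1; sodium hydrogencarbonate, [Na+].OC([O-])=O
Why: O-sulfation of a phenol with SO3·pyridine should be site-specific because O7'' is the only free hydroxyl, and the monoester is stable as its sodium salt.

Step 13
Reactants: 16 sodium 7''-O-sulfate
Product: 18 target 8-[(2R,3S)-5,7-dihydroxy-2-(4-hydroxyphenyl)-4-oxochroman-3-yl]-2-(3,4-dihydroxyphenyl)-5-hydroxy-4-oxochromen-7-yl hydrogen sulfate, via sodium salt of the target 17 (not isolated)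
Conditions: H2 (1 atm), Pd/C, THF/MeOH/H2O, rt; then 1 M HCl (1 equiv), 0 °C, C18 desalting, lyophilisation
Reagents that add atoms: none
Why: Catalytic hydrogenolysis of benzylic C–O bonds should cleave the benzyl ethers, the BBn ether (to 4-methylphenol and toluene) and the diphenylmethylene ketal (to diphenylmethane) while the aryl sulfate salt, the flavone and the flavanone are expected to persist at 1 atm, and cold protonation then gives the hydrogen sulfate without touching C2 or C3.

**Compound list**

1 | luteolin | O=c1cc(-c2ccc(O)c(O)c2)oc2cc(O)cc(O)c12 | starting material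
2 | 3',4'-O-(diphenylmethylene)luteolin, 2-(2,2-diphenyl-1,3-benzodioxol-5-yl)-5,7-dihydroxychromen-4-one | O=c1cc(-c2ccc3c(c2)OC(c2ccccc2)(c2ccccc2)O3)oc2cc(O)cc(O)c12 | intermediate
3 | 7-O-triisopropylsilyl ether of 2 (5-OH free) | O=c1cc(-c2ccc3c(c2)OC(c2ccccc2)(c2ccccc2)O3)oc2cc(O[Si](C(C)C)(C(C)C)C(C)C)cc(O)c12 | intermediate
4 | 5-O-benzyl-3',4'-O-(diphenylmethylene)-7-O-(triisopropylsilyl)luteolin | O=c1cc(-c2ccc3c(c2)OC(c2ccccc2)(c2ccccc2)O3)oc2cc(O[Si](C(C)C)(C(C)C)C(C)C)cc(OCc3ccccc3)c12 | intermediate
5 | 8-iodo derivative of 4 | O=c1cc(-c2ccc3c(c2)OC(c2ccccc2)(c2ccccc2)O3)oc2c(I)c(O[Si](C(C)C)(C(C)C)C(C)C)cc(OCc3ccccc3)c12 | intermediate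
6 | 2,4,6-trihydroxyacetophenone | CC(=O)c1c(O)cc(O)cc1O | starting material
7 | 1-(4-benzyloxy-2,6-dihydroxyphenyl)ethanone | CC(=O)c1c(O)cc(OCc2ccccc2)cc1O | intermediate
8 | 4-benzyloxybenzyl chloride | ClCc1ccc(OCc2ccccc2)cc1 | starting material
9 | 1-[4-benzyloxy-2-(4-benzyloxybenzyloxy)-6-hydroxyphenyl]ethanone | CC(=O)c1c(O)cc(OCc2ccccc2)cc1OCc1ccc(OCc2ccccc2)cc1 | intermediate
10 | 1-[4-benzyloxy-2,6-bis(4-benzyloxybenzyloxy)phenyl]ethanone | CC(=O)c1c(OCc2ccc(OCc3ccccc3)cc2)cc(OCc2ccccc2)cc1OCc1ccc(OCc2ccccc2)cc1 | intermediate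
11 | deoxybenzoin, 1-[4-benzyloxy-2,6-bis(4-benzyloxybenzyloxy)phenyl]-2-(luteolin-8-yl)ethanone with the luteolin unit protected as in 4 | O=C(Cc1c(O[Si](C(C)C)(C(C)C)C(C)C)cc(OCc2ccccc2)c2c(=O)cc(-c3ccc4c(c3)OC(c3ccccc3)(c3ccccc3)O4)oc12)c1c(OCc2ccc(OCc3ccccc3)cc2)cc(OCc2ccccc2)cc1OCc1ccc(OCc2ccccc2)cc1 | intermediate
12 | diazo ketone, 11 with a diazo group on the carbon between the ketone and luteolin C8 | O=C(C(=[N+]=[N-])c1c(O[Si](C(C)C)(C(C)C)C(C)C)cc(OCc2ccccc2)c2c(=O)cc(-c3ccc4c(c3)OC(c3ccccc3)(c3ccccc3)O4)oc12)c1c(OCc2ccc(OCc3ccccc3)cc2)cc(OCc2ccccc2)cc1OCc1ccc(OCc2ccccc2)cc1 | intermediate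
13 | cis C3 epimer of 14, (2R,3R), the kinetic insertion product to the extent that insertion is cis-selective | O=C1c2c(OCc3ccc(OCc4ccccc4)cc3)cc(OCc3ccccc3)cc2O[C@@H](c2ccc(OCc3ccccc3)cc2)[C@H]1c1c(O[Si](C(C)C)(C(C)C)C(C)C)cc(OCc2ccccc2)c2c(=O)cc(-c3ccc4c(c3)OC(c3ccccc3)(c3ccccc3)O4)oc12 | intermediate
14 | (2R,3S)-2,3-trans protected biflavonoid: flavanone with 5-O-BBn, 7-O-benzyl and 4'-O-benzyl, C3 bonded to C8'' of the luteolin unit carrying 5''-O-benzyl, 7''-O-triisopropylsilyl and 3''',4'''-O-diphenylmethylene | O=C1c2c(OCc3ccc(OCc4ccccc4)cc3)cc(OCc3ccccc3)cc2O[C@@H](c2ccc(OCc3ccccc3)cc2)[C@@H]1c1c(O[Si](C(C)C)(C(C)C)C(C)C)cc(OCc2ccccc2)c2c(=O)cc(-c3ccc4c(c3)OC(c3ccccc3)(c3ccccc3)O4)oc12 | intermediate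
15 | 7''-phenol, 14 without the silyl group, (2R,3S) | O=C1c2c(OCc3ccc(OCc4ccccc4)cc3)cc(OCc3ccccc3)cc2O[C@@H](c2ccc(OCc3ccccc3)cc2)[C@@H]1c1c(O)cc(OCc2ccccc2)c2c(=O)cc(-c3ccc4c(c3)OC(c3ccccc3)(c3ccccc3)O4)oc12 | intermediate
16 | sodium 7''-O-sulfate of 15, (2R,3S) | O=C1c2c(OCc3ccc(OCc4ccccc4)cc3)cc(OCc3ccccc3)cc2O[C@@H](c2ccc(OCc3ccccc3)cc2)[C@@H]1c1c(OS(=O)(=O)[O-])cc(OCc2ccccc2)c2c(=O)cc(-c3ccc4c(c3)OC(c3ccccc3)(c3ccccc3)O4)oc12.[Na+] | intermediate
17 | sodium salt of the target, (2R,3S) | O=C1c2c(O)cc(O)cc2O[C@@H](c2ccc(O)cc2)[C@@H]1c1c(OS(=O)(=O)[O-])cc(O)c2c(=O)cc(-c3ccc(O)c(O)c3)oc12.[Na+] | intermediate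
18 | CNP0314990.1, 8-[(2R,3S)-5,7-dihydroxy-2-(4-hydroxyphenyl)-4-oxochroman-3-yl]-2-(3,4-dihydroxyphenyl)-5-hydroxy-4-oxochromen-7-yl hydrogen sulfate (2,3-trans) | O=C1c2c(O)cc(O)cc2O[C@@H](c2ccc(O)cc2)[C@@H]1c1c(OS(=O)(=O)O)cc(O)c2c(=O)cc(-c3ccc(O)c(O)c3)oc12 | target

**Step count and risks**

Total step count: 13. Longest linear sequence: 10 steps (luteolin through steps 1–4 and 8–13).

Steps most likely to fail:

1. Step 10. The carbene may be captured by the ring A ether oxygen, giving a five-membered oxonium ylide that shifts its benzyl group to C3. Nitrogen loss at the congested diazo carbon may be slow. The catalyst may discriminate poorly between the two enantiotopic benzylic hydrogens. The fallback sets out from 11 and closes ring C by condensation instead. MgBr2·OEt2 in CH2Cl2/Et2O at 0 °C should remove one of the two equivalent ortho BBn ethers by chelation to the ketone, the 4-alkoxybenzyl ether being far more labile than the plain benzyl ether at O5''. This gives the 2-hydroxy deoxybenzoin 1-[4-benzyloxy-2-(4-benzyloxybenzyloxy)-6-hydroxyphenyl]-2-(luteolin-8-yl)ethanone F1. Piperidine-mediated condensation of F1 with commercial 4-benzyloxybenzaldehyde in refluxing EtOH (Knoevenagel condensation, then intramolecular oxa-Michael addition) should give the racemic 2,3-trans flavanone F2. Preparative HPLC of F2 on a chiral stationary phase then gives the (2R,3S) enantiomer, and the fallback comes back to the route at 14.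

2. Step 8. Oxidative addition and enolate coupling at the di-ortho-substituted C8–I bond may be outrun by protodeiodination or by enolate attack on the flavone. The fallback sets out from 5 and 10 and reverses the polarity of the coupling. Miyaura borylation of 5 (B2pin2, Pd(dppf)Cl2, KOAc, dioxane, 80 °C) should give the 8-(pinacolboryl)flavone F3. Deprotonation of 10 with LiN(SiMe3)2 (THF, −78 °C) and bromination of the enolate with NBS should give the α-bromo ketone F4 without bromination of the electron-rich rings. Suzuki–Miyaura coupling of F3 with F4 (Pd(OAc)2, tri(1-naphthyl)phosphine, K3PO4, THF/H2O, rt) comes back to the route at 11.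

3. Step 9. The methylene between two twisted, di-ortho-substituted aryl groups may be too shielded for complete diazo transfer, and long exposure to DBU may erode the silyl ether. The fallback sets out from 10, installs the diazo group before the aryl group, and so also bypasses step 8. LiN(SiMe3)2 and CF3CO2CH2CF3 (THF, −78 °C) should give the trifluoroacetyl ketone F5. Detrifluoroacetylative diazo transfer (MsN3, Et3N, H2O, MeCN) should give the diazomethyl ketone F6. Pd-catalysed C–H arylation of F6 with 5, with retention of the diazo group (Pd(PPh3)4, Ag2CO3, Et3N, toluene, rt), comes back to the route at 12.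

**Further compounds**

F1 | step 10 | 1-[4-benzyloxy-2-(4-benzyloxybenzyloxy)-6-hydroxyphenyl]-2-(luteolin-8-yl)ethanone, luteolin unit protected as in 4 | O=C(Cc1c(O[Si](C(C)C)(C(C)C)C(C)C)cc(OCc2ccccc2)c2c(=O)cc(-c3ccc4c(c3)OC(c3ccccc3)(c3ccccc3)O4)oc12)c1c(O)cc(OCc2ccccc2)cc1OCc1ccc(OCc2ccccc2)cc1
F2 | step 10 | racemate of 14, (2R*,3S*)-2,3-trans (one enantiomer drawn) | O=C1c2c(OCc3ccc(OCc4ccccc4)cc3)cc(OCc3ccccc3)cc2O[C@@H](c2ccc(OCc3ccccc3)cc2)[C@@H]1c1c(O[Si](C(C)C)(C(C)C)C(C)C)cc(OCc2ccccc2)c2c(=O)cc(-c3ccc4c(c3)OC(c3ccccc3)(c3ccccc3)O4)oc12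
F3 | step 8 | 8-(4,4,5,5-tetramethyl-1,3,2-dioxaborolan-2-yl) derivative of 4 | O=c1cc(-c2ccc3c(c2)OC(c2ccccc2)(c2ccccc2)O3)oc2c(B3OC(C)(C)C(C)(C)O3)c(O[Si](C(C)C)(C(C)C)C(C)C)cc(OCc3ccccc3)c12
F4 | step 8 | 2-bromo-1-[4-benzyloxy-2,6-bis(4-benzyloxybenzyloxy)phenyl]ethanone | O=C(CBr)c1c(OCc2ccc(OCc3ccccc3)cc2)cc(OCc2ccccc2)cc1OCc1ccc(OCc2ccccc2)cc1
F5 | step 9 | 4,4,4-trifluoro-1-[4-benzyloxy-2,6-bis(4-benzyloxybenzyloxy)phenyl]butane-1,3-dione | O=C(CC(=O)C(F)(F)F)c1c(OCc2ccc(OCc3ccccc3)cc2)cc(OCc2ccccc2)cc1OCc1ccc(OCc2ccccc2)cc1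
F6 | step 9 | 2-diazo-1-[4-benzyloxy-2,6-bis(4-benzyloxybenzyloxy)phenyl]ethanone | [N-]=[N+]=CC(=O)c1c(OCc2ccc(OCc3ccccc3)cc2)cc(OCc2ccccc2)cc1OCc1ccc(OCc2ccccc2)cc1
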